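## Retrosynthetic overview

1. The last bond is C13–O9. Both spiro rings (tetrahydrofuran and 2,3-dihydrofuran) come at once from a 3-substituted furan carrying the 9α-OH, by a dearomative hydroalkoxylation that sets C13.
2. The 9α-hydroxy furan comes from a 9α,11-spiro-epoxide and a 3-furylmethyl Grignard reagent (C11–C12). The C9–O bond comes from α-face epoxidation of a C9 exocyclic methylene, which sets C9.
3. The methylene compound comes from the C9 ketone of a 6β-acetoxy trans-decalin, itself from a trans-6,9-dione (C6 reduced from the α face; C5 and C8 set by equilibration).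
4. The dione comes from a catalytic enantioselective Diels–Alder reaction of 2,6-dimethylbenzoquinone (ring B) with 4-methyl-1,3-pentadiene (ring A), which sets C10.
5. Ring order: ring B (quinone), ring A (cycloaddition), epoxide, then the spiro tetrahydrofuran with the dihydrofuran unmasked from the furan.

Numbering: positions are given in drimane/labdane numbering (C10 angular methyl β, C4 gem-dimethyl, C8 methyl, C9 carries the side chain C11–C16); α is below and β above the ring plane.

Assumption: the (R) boron catalyst (step 1) and the (R,R) cobalt catalyst (step 8) are written as the matched antipodes; which antipode is matched has to be found in one screening run each, and the mirror-image catalyst is used if needed.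

## Route

Step 1
Reactants: 1 2,6-dimethyl-1,4-benzoquinone; 2 4-methyl-1,3-pentadiene
Product: 3 cis-fused adduct (4aR,8aS)-2,5,5,8a-tetramethyl-4a,5,8,8a-tetrahydronaphthalene-1,4-dione
Conditions: (R)-B-(o-tolyl)-diphenylprolinol oxazaborolidine·HNTf2 (20 mol %), 2 (3 equiv), CH2Cl2, −78 → −20 °C
Reagents that add atoms: none
Why: Lewis-acid-catalysed endo Diels–Alder reaction in which the cationic boron binds the unhindered, more basic C6 carbonyl, so the CH2 end of the diene bonds to the methyl-bearing carbon (C10) and the CMe2 end to the CH carbon (C5), while the chiral oxazaborolidinium shields one face and sets the C10 quaternary centre (C5 forms cis and is corrected in step 2).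

Step 2
Reactants: 3 cis-fused adduct
Product: 5 trans-fused dione (2R,4aS,8aS)-2,5,5,8a-tetramethyloctahydronaphthalene-1,4-dione, via cis-fused saturated dione 4 (not isolated)
Conditions: H2 (1 atm), 10% Pd/C, EtOAc, rt; filter; then NaOMe (0.2 equiv), MeOH, rt
Reagents that add atoms: none
Why: Catalytic hydrogenation saturates both C=C bonds, then methoxide-mediated enolisation equilibrates C5 (α to the C6 ketone) to the trans ring fusion and C8 (α to the C9 ketone) to the equatorial 8α-methyl, an 8β-methyl being 1,3-diaxial to the C10 methyl (thermodynamic epimerisation).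

Step 3
Reactants: 5 trans-fused dione
Product: 7 6β-acetoxy-11-nordriman-9-one (8βH), via lithium alkoxide 6 (not isolated)
Conditions: LiBH(s-Bu)3 (1.1 equiv), THF, −78 °C; then Ac2O (4 equiv), DMAP (0.2 equiv), −78 °C → rt
Reagents that add atoms: acetic anhydride, CC(=O)OC(C)=O
Why: Bulky-hydride ketone reduction followed by O-acylation of the alkoxide; the hydride takes the C6 ketone rather than the C9 ketone flanked by a quaternary and a tertiary carbon, and can only approach from the α face because the β face is closed by the syn-axial C10 and C4β methyls, giving the axial 6β-oxygen.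

Step 4
Reactants: 7 6β-acetoxy-11-nordriman-9-one
Product: 8 6β-acetoxydrim-9(11)-ene (8βH)
Conditions: Zn, CH2Br2, TiCl4 (pre-formed slurry, 3 equiv), THF/CH2Cl2, 0 °C → rt
Reagents that add atoms: dibromomethane, BrCBr
Why: Takai–Lombardo methylenation (gem-dizinc/titanium methylidene) is non-basic and takes a hindered ketone in the presence of an ester, so C8 and the acetate are untouched.

Step 5
Reactants: 8 6β-acetoxydrim-9(11)-ene
Product: 9 6β-acetoxy-9α,11-epoxydrimane (8βH)
Conditions: m-CPBA (1.3 equiv), NaHCO3, CH2Cl2, 0 °C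
Reagents that add atoms: m-chloroperbenzoic acid, OOC(=O)c1cccc(Cl)c1
Why: Prilezhaev epoxidation in which the peracid reaches the exocyclic alkene from the α face, anti to the axial C10 methyl that flanks the β face, forming the C9–O bond with the 9α configuration (C11 equatorial, β).

Step 6
Reactants: 10 3-furanmethanol
Product: 11 3-(chloromethyl)furan
Conditions: SOCl2 (1.1 equiv), pyridine (1.1 equiv), Et2O, 0 °C; used at once as a dried solution
Reagents that add atoms: thionyl chloride, O=S(Cl)Cl
Why: Chlorination of a primary alcohol through its chlorosulfite (SN2), with no stereocentre involved.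

Step 7
Reactants: 9 6β-acetoxy-9α,11-epoxydrimane; 11 3-(chloromethyl)furan
Product: 13 6β-acetoxy-15,16-epoxylabda-13(16),14-dien-9α-ol (8βH), via 3-furylmethylmagnesium chloride 12 (not isolated)
Conditions: 11, Mg, THF, 0 °C (slow addition); then 9, CuI (10 mol %), THF, −40 → −10 °C; aq NH4Cl
Reagents that add atoms: none
Why: Copper-catalysed Grignard (organocuprate) SN2 opening of the spiro-epoxide at its CH2 carbon (C11) forms C11–C12 and leaves the C9–O bond and configuration untouched, and the axial 6β-acetate, shielded by two syn-axial methyls, should outlast the reagent at −40 °C.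

Step 8
Reactants: 13 6β-acetoxy-15,16-epoxylabda-13(16),14-dien-9α-ol
Product: 14 (13S)-6β-acetoxy-9α,13:15,16-diepoxylabd-14-ene (8βH), the target
Conditions: (R,R)-Co(salen) [(R,R)-N,N′-bis(3,5-di-tert-butylsalicylidene)-1,2-cyclohexanediamine complex of divalent cobalt, C36H52CoN2O2] (5 mol %), N-fluoro-2,4,6-trimethylpyridinium tetrafluoroborate (1.3 equiv), PhSiH3 (1.3 equiv), 2,4,6-collidine (1 equiv), PhCF3, 0 °C, Ar
Reagents that add atoms: none
Why: Proposed new method: a cobalt-hydride hydrogen-atom transfer to an aromatic furan followed by radical–polar crossover (a dearomative Markovnikov hydroalkoxylation), in which the trivalent Co–H made from the fluoride-oxidised catalyst and PhSiH3 gives H• to C16 to form the tertiary oxygen-conjugated allyl radical, oxidation through a tetravalent alkylcobalt gives the 2H-furanium/allyl cation, and the axial 9α-OH closes 5-exo at C13 (the only carbon it can reach) inside the chiral salen pocket, which is meant to fix 13S, while collidine takes up the proton so the acid-labile enol ether survives and the oxidant/silane pair pays for the lost aromaticity that makes a plain acid-catalysed addition uphill; the closest known reaction is the Co(salen)/N-fluoropyridinium/silane (Mukaiyama-type) hydroalkoxylation of unactivated alkenes, not yet shown on a furan ring.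

## Compound list

1 | 2,6-dimethyl-1,4-benzoquinone | CC1=CC(=O)C=C(C)C1=O | starting material
2 | 4-methyl-1,3-pentadiene | CC(C)=CC=C | starting material
3 | cis-fused adduct, (4aR,8aS)-2,5,5,8a-tetramethyl-4a,5,8,8a-tetrahydronaphthalene-1,4-dione (11-nor-5β-drima-2,7-diene-6,9-dione) | O=C1C=C(C)C(=O)[C@@]2(C)CC=CC(C)(C)[C@@H]12 | intermediate
4 | cis-fused saturated dione, (4aR,8aS)-2,5,5,8a-tetramethyloctahydronaphthalene-1,4-dione (C2 epimers) | O=C1CC(C)C(=O)[C@@]2(C)CCCC(C)(C)[C@@H]12 | intermediate
5 | trans-fused dione, (2R,4aS,8aS)-2,5,5,8a-tetramethyloctahydronaphthalene-1,4-dione (11-nordrimane-6,9-dione, 5α-H, 8α-CH3) | O=C1C[C@@H](C)C(=O)[C@@]2(C)CCCC(C)(C)[C@H]12 | intermediate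
6 | lithium 6β-alkoxide of 6β-hydroxy-11-nordriman-9-one (8βH) | [Li+].[O-][C@@H]1C[C@@H](C)C(=O)[C@@]2(C)CCCC(C)(C)[C@H]12 | intermediate
7 | 6β-acetoxy-11-nordriman-9-one (5α-H, 8α-CH3, axial acetate) | CC(=O)O[C@@H]1C[C@@H](C)C(=O)[C@@]2(C)CCCC(C)(C)[C@H]12 | intermediate
8 | 6β-acetoxydrim-9(11)-ene (8α-CH3, exocyclic C9=CH2) | CC(=O)O[C@@H]1C[C@@H](C)C(=C)[C@@]2(C)CCCC(C)(C)[C@H]12 | intermediate
9 | 6β-acetoxy-9α,11-epoxydrimane (spiro-epoxide, oxygen α, CH2 β) | CC(=O)O[C@@H]1C[C@@H](C)[C@]2(CO2)[C@@]2(C)CCCC(C)(C)[C@H]12 | intermediate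
10 | 3-furanmethanol | OCc1ccoc1 | starting material
11 | 3-(chloromethyl)furan | ClCc1ccoc1 | intermediate
12 | 3-furylmethylmagnesium chloride | Cl[Mg]Cc1ccoc1 | intermediate
13 | 6β-acetoxy-15,16-epoxylabda-13(16),14-dien-9α-ol (8α-CH3; 2-(3-furyl)ethyl chain β on C9) | CC(=O)O[C@@H]1C[C@@H](C)[C@](O)(CCc2ccoc2)[C@@]2(C)CCCC(C)(C)[C@H]12 | intermediate
14 | (13S)-6β-acetoxy-9α,13:15,16-diepoxylabd-14-ene (8α-CH3; the OCH2 of the dihydrofuran lies on the C10 side of the tetrahydrofuran ring) | CC(=O)O[C@@H]1C[C@@H](C)[C@]2(CC[C@@]3(C=COC3)O2)[C@@]2(C)CCCC(C)(C)[C@H]12 | target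

## Step count and risks

Total steps: 8. Longest linear sequence: 7 (steps 1, 2, 3, 4, 5, 7, 8; step 6 is a one-step side branch).

**Step 8 (proposed new step).**
- Possible failures: the cobalt hydride may not transfer hydrogen to the furan at a useful rate; the product enol ether (C14=C15) or the furan may be attacked by the hydride or by the N–F oxidant; C13 may form as the wrong epimer, since the substrate bias is small.
- First measures: stop at partial conversion and recycle 13; screen both catalyst antipodes.
- Fallback (known chemistry), from 13 back to 14: Photo-oxygenation of 13 (O2, hν, rose bengal, i-Pr2NEt, CH2Cl2, −78 °C) gives γ-hydroxybutenolide F7. The hindered base removes the proton at the unhindered C15, so the carbonyl ends at C15 and the hemiacetal at C16. NaBH4 (MeOH, 0 °C, then dilute acid) gives butenolide F8. DBU (toluene, 60 °C) closes the 9α-OH onto C13 by reversible oxa-Michael addition to give spirolactone F9 together with its C13 epimer F10, which is separated and re-equilibrated. i-Bu2AlH (1.1 equiv, CH2Cl2, −78 °C; the shielded axial acetate is far slower than the γ-lactone) gives lactol F11. MsCl/Et3N (CH2Cl2, −40 → 0 °C) dehydrates it to the enol ether 14.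

**Step 1.**
- Possible failures: 4-methyl-1,3-pentadiene is a sluggish diene (the Z-methyl disfavours the s-cis form) and may polymerise under the cationic catalyst; the enantiomeric excess may be low.
- Fallback, from 1 and 2 back to 5: The cycloaddition is run with stoichiometric BF3·OEt2 (CH2Cl2, −40 °C), which keeps the same regiochemistry and gives 3 as the racemate, that is 3 plus mirror-image adduct F1. Step 2 as written then gives racemic trans-dione through mirror-image cis-dione F2, that is 5 plus mirror-image trans-dione F3. Preparative chromatography on a chiral stationary phase (SFC) delivers 5, so enantiocontrol comes from resolution and not from the catalyst.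

**Step 7.**
- Possible failures: the benzylic-type Grignard reagent 12 may couple with itself or react through furan C2; the neopentyl-like epoxide CH2 is slow, and magnesium halide may open or rearrange the epoxide; the acetate may be attacked.
- Fallback, from 11 and 9 back to 13: PhSO2Na (DMF, rt) turns 11 into 3-[(phenylsulfonyl)methyl]furan F4. n-BuLi (THF, −78 °C) gives lithiated sulfone F5, which opens 9 at C11 in the presence of BF3·OEt2 (−78 °C) to give hydroxy sulfone F6. Na(Hg), Na2HPO4 (MeOH/THF, −20 °C) removes the sulfonyl group to give 13.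

## Further compounds

F1 | step 1 | mirror-image adduct, (4aS,8aR)-2,5,5,8a-tetramethyl-4a,5,8,8a-tetrahydronaphthalene-1,4-dione | O=C1C=C(C)C(=O)[C@]2(C)CC=CC(C)(C)[C@H]12
F2 | step 1 | mirror-image cis-dione, (4aS,8aR)-2,5,5,8a-tetramethyloctahydronaphthalene-1,4-dione (C2 epimers) | O=C1CC(C)C(=O)[C@]2(C)CCCC(C)(C)[C@H]12
F3 | step 1 | mirror-image trans-dione, (2S,4aR,8aR)-2,5,5,8a-tetramethyloctahydronaphthalene-1,4-dione | O=C1C[C@H](C)C(=O)[C@]2(C)CCCC(C)(C)[C@@H]12
F4 | step 7 | 3-[(phenylsulfonyl)methyl]furan | O=S(=O)(Cc1ccoc1)c1ccccc1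
F5 | step 7 | lithiated sulfone, [(3-furyl)(phenylsulfonyl)methyl]lithium | [Li]C(c1ccoc1)S(=O)(=O)c1ccccc1
F6 | step 7 | hydroxy sulfone, 6β-acetoxy-12-(phenylsulfonyl)-15,16-epoxylabda-13(16),14-dien-9α-ol (C12 epimers) | CC(=O)O[C@@H]1C[C@@H](C)[C@](O)(CC(c2ccoc2)S(=O)(=O)c2ccccc2)[C@@]2(C)CCCC(C)(C)[C@H]12
F7 | step 8 | γ-hydroxybutenolide, 6β-acetoxy-9α,16-dihydroxylabd-13-en-15,16-olide (C16 epimers) | CC(=O)O[C@@H]1C[C@@H](C)[C@](O)(CCC2=CC(=O)OC2O)[C@@]2(C)CCCC(C)(C)[C@H]12
F8 | step 8 | butenolide, 6β-acetoxy-9α-hydroxylabd-13-en-15,16-olide | CC(=O)O[C@@H]1C[C@@H](C)[C@](O)(CCC2=CC(=O)OC2)[C@@]2(C)CCCC(C)(C)[C@H]12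
F9 | step 8 | spirolactone, (13S)-6β-acetoxy-9α,13-epoxylabdan-15,16-olide | CC(=O)O[C@@H]1C[C@@H](C)[C@]2(CC[C@@]3(CC(=O)OC3)O2)[C@@]2(C)CCCC(C)(C)[C@H]12
F10 | step 8 | C13 epimer, (13R)-6β-acetoxy-9α,13-epoxylabdan-15,16-olide | CC(=O)O[C@@H]1C[C@@H](C)[C@]2(CC[C@]3(CC(=O)OC3)O2)[C@@]2(C)CCCC(C)(C)[C@H]12
F11 | step 8 | lactol, (13S)-6β-acetoxy-9α,13:15,16-diepoxylabdan-15-ol (C15 epimers) | CC(=O)O[C@@H]1C[C@@H](C)[C@]2(CC[C@@]3(CC(O)OC3)O2)[C@@]2(C)CCCC(C)(C)[C@H]12
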